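The numbers of this flask come from no measurement; the run is a simulation.

In mM per minute, an empty solution takes up 0.812 mM min⁻¹ from solid J, and this feed is where I start.

    J ⇌ L, rate k1*(cs1 - [L]) while solid is left; crystals form when [L] > cs1 (cs1 = 4.1 mM, k1 = 0.0033 s⁻¹)
    L + Q → L.Q (k2 = 1.9 M⁻¹ s⁻¹)
    G ⇌ L.Q, rate k3*(cs3 - [L.Q]) while solid is left; crystals form when [L.Q] > cs3 (cs3 = 0.20 mM, k3 = 0.093 s⁻¹)
    Q → X (k4 = 0.0033 s⁻¹)

J 10 mM; Q 7.00 mM; time 3.0 min

- epsilon: doubling the amount of Q, all else as stated
- beta: doubling the solubility in step 3, all else as stated
- theta: doubling the solubility in step 1, all else as stated
- delta: doubling the dissolution coefficient of step 3, all else as stated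

- L.Q and G together at 3.0 min, in percent of the J charged
- the change that raises the amount of L.Q and G together at 3.0 min, in percent of the J charged most ("none" if none brings more than 2 percentage points) (epsilon / beta / theta / delta / none)
- amount of L.Q and G together at 3.0 min, in percent of the J charged, after theta

- what is said of L.Q includes G
- J, G is a solid; its amount is given per volume of the solution
- at the start none of J is in solution
- run time (flask): 3.0 min

I build the flask up one process at a time. With step 1 alone and L removed the moment it dissolves, the feed over the run comes to 24.4% of the J charged.

Now Q catches L with a pseudo-first-order constant, k2 times [Q], which is 0.798 min⁻¹ at the charged [Q]. I reckon with what is left, not what is made. Of a steady feed, with c that constant held steady and t the time, the fraction still uncaught at the end is the average of exp(−ct) over the run, here 38.0%, so the figure falls to 15.1%.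

Next comes step 4. By it alone, 74.3% of Q is left at mid-run, so I take 5.20 mM as the run's value. The constant becomes 0.593 min⁻¹, the fraction left becomes 46.7%, and the figure falls to 13.0%.

Last, the feed slackens as [L] rises, which acts as a further loss k1 on L, so the total loss constant is 0.791 min⁻¹. Its fraction left is 38.2%. The caught share, meaning the part of the empty-solution feed that stands as L.Q and G at the end, is the fraction gone times the part of the loss that goes through Q: 46.3%. I commit to 11.3%.

Step 3 moves material between L.Q and G, which count together, so beta and delta score zero. Theta doubles the feed and keeps the caught share, giving 22.6%. Epsilon doubles the constant to 1.19 min⁻¹, for a caught share of 65.4%. My choice is theta.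

The forecast gives 9.8%, below my figure, and theta with 18.1%, also below mine, holding that “Dissolution of J limits the rate”.

The flask gives 9.84%, and theta is the best change, gaining 8.4 percentage points against 4.7 points for epsilon, to reach 18.2%. At 3.00 min this flask holds 10.7% of the J charged as dissolved L. Set against the feed, its result is a caught share of 40.3%, where I carried 46.3%. In the neighbour flask with 1.8 mM of Q, the constant is 0.152 min⁻¹, the caught share 16.6%, and the reckoned yield 4.05%; that flask gives 3.31%.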